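The strategy rests on cutting C2–C3 of the 14-membered carbocycle (C1 = CHOAc, C4(Me)=C5–C6=C7(iPr), C10 carbinol, C11 and C14 the tetrahydrofuran carbons) by a retro-Claisen transform. The feature exploited is the γ,δ-unsaturated carbonyl pattern C1–C2–C3–C4=C5 with its E-trisubstituted alkene, plus the bond from C1 to the quaternary ether carbon C14, so that C1 can enter as the carbonyl of a lactone. One thermal [3,3]-shift forms C2–C3, the C4=C5 alkene and the C1 ketone while enlarging a 12-membered oxacycle by two carbons. Its precursor is the methylenated macrolactone between the C1 acid and a C5 dienol bearing isopropenyl, with C10 silylated and the cis-tetrahydrofuran in place.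

Key step: step 13

Remark: the C1–C14 numbering of the carbocycle is used throughout, and ring sizes are counted through C12–C13 (one atom fewer through the ring oxygen). C5 is carried as a mixture of epimers from step 9 to step 12 because step 13 turns it into an sp2 carbon. In the SMILES of the titanium–aluminium reagent of step 12 the bridging chloride is drawn as a chloronium–aluminate pair.

**Route**

Step 1
Reactants: 1 (S)-linalool, (3S)-3,7-dimethylocta-1,6-dien-3-ol
Product: 2 (2E,6S)-2,6-dimethylocta-2,7-diene-1,6-diol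
Conditions: SeO2 (10 mol %), t-BuOOH, salicylic acid (cat.), CH2Cl2, rt
Reagents that add atoms: tert-butyl hydroperoxide, CC(C)(C)OO
Why: Catalytic SeO2 allylic oxidation (ene reaction then [2,3]-shift) attacks the electron-rich trisubstituted alkene and hydroxylates its E-methyl group, the future C9, leaving the vinyl carbinol and the linalool stereocentre (future C14) untouched.

Step 2
Reactants: 2 (2E,6S)-2,6-dimethylocta-2,7-diene-1,6-diol
Product: 4 (2S)-2-[(2R,5S)-5-ethenyl-5-methyloxolan-2-yl]propane-1,2-diol, via (2S,3S)-epoxy alcohol 3 (not isolated)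
Conditions: Ti(OiPr)4 (10 mol %), L-(+)-diethyl tartrate (12 mol %), t-BuOOH, 4 Å MS, CH2Cl2, −20 °C; then CSA (30 mol %), −20 °C to rt
Reagents that add atoms: tert-butyl hydroperoxide, CC(C)(C)OO
Why: Sharpless asymmetric epoxidation of the primary allylic alcohol with the L-(+)-tartrate ligand should give the (2S,3S)-epoxide under catalyst control, and acid then triggers 5-exo opening by the tertiary hydroxyl at the epoxide carbon remote from CH2OH with inversion, which sets C11 as R, keeps the C10–O bond (S) and places the two side chains cis on the new tetrahydrofuran.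

Step 3
Reactants: 4 (2S)-2-[(2R,5S)-5-ethenyl-5-methyloxolan-2-yl]propane-1,2-diol
Product: 5 (2R,5S)-2-[(2S)-1,2-bis(triethylsilyloxy)propan-2-yl]-5-ethenyl-5-methyloxolane
Conditions: Et3SiOTf (2.5 equiv), 2,6-lutidine, CH2Cl2, −78 to 0 °C
Reagents that add atoms: triethylsilyl trifluoromethanesulfonate, CC[Si](CC)(CC)OS(=O)(=O)C(F)(F)F
Why: Silyl triflate with a hindered pyridine base silylates the tertiary as well as the primary hydroxyl (silyl ether formation), so C10 receives the protecting group it keeps to the end, which later prevents its oxygen from adding to the C1 carbonyl or to the enol ether.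

Step 4
Reactants: 5 (2R,5S)-2-[(2S)-1,2-bis(triethylsilyloxy)propan-2-yl]-5-ethenyl-5-methyloxolane
Product: 7 methyl (2S,5R)-5-[(2S)-1,2-bis(triethylsilyloxy)propan-2-yl]-2-methyloxolane-2-carboxylate, via C1 aldehyde 6 (not isolated)
Conditions: O3, NaOH (2.5 M in MeOH), CH2Cl2, −78 °C
Reagents that add atoms: ozone, [O-][O+]=O; methanol, CO
Why: Ozonolysis of the only alkene in methanolic NaOH gives the non-enolisable C1 aldehyde, whose methyl hemiacetal is oxidised further by ozone to the methyl ester (direct oxidative cleavage of an alkene to an ester), and no bond to C14 is broken.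

Step 5
Reactants: 7 methyl (2S,5R)-5-[(2S)-1,2-bis(triethylsilyloxy)propan-2-yl]-2-methyloxolane-2-carboxylate
Product: 9 methyl (2S,5R)-2-methyl-5-[(2R)-1-oxo-2-(triethylsilyloxy)propan-2-yl]oxolane-2-carboxylate, via alkoxysulfonium chloride 8 (not isolated)
Conditions: (COCl)2, DMSO, CH2Cl2, −78 to −40 °C; Et3N, −78 to 0 °C
Reagents that add atoms: none
Why: Under Swern conditions the activated sulfoxide cleaves a primary triethylsilyl ether and oxidises that carbon directly to the aldehyde, while the tertiary silyl ether is too hindered to react and the quaternary C10 cannot epimerise (its descriptor changes to R only through the priority rules).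

Step 6
Reactants: 9 methyl (2S,5R)-2-methyl-5-[(2R)-1-oxo-2-(triethylsilyloxy)propan-2-yl]oxolane-2-carboxylate
Product: 10 methyl (2S,5R)-2-methyl-5-[(2S)-2-(triethylsilyloxy)but-3-en-2-yl]oxolane-2-carboxylate
Conditions: Ph3PCH3Br, KN(SiMe3)2, THF, 0 °C; then 9, −78 to 0 °C
Reagents that add atoms: methyltriphenylphosphonium bromide, C[P+](c1ccccc1)(c1ccccc1)c1ccccc1.[Br-]
Why: Wittig methylenation with the small unstabilised ylide converts the aldehyde into the C9=C8 vinyl group much faster than the ylide can attack the α-quaternary methyl ester.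

Step 7
Reactants: 11 3-methylbut-1-yne; 12 methacrolein (2-methylprop-2-enal)
Product: 14 rac-2,6-dimethylhept-1-en-4-yn-3-ol, via lithium acetylide 13 (not isolated)
Conditions: n-BuLi, THF, −78 °C; then 12, −78 to −20 °C; aq NH4Cl
Reagents that add atoms: none
Why: The lithium acetylide adds 1,2 to the enal (alkynylation of an aldehyde) to give the C5 carbinol as a racemate, which is sufficient because C5 is erased in step 13.

Step 8
Reactants: 14 rac-2,6-dimethylhept-1-en-4-yn-3-ol
Product: 16 rac-(4Z)-5-iodo-2,6-dimethylhepta-1,4-dien-3-ol, via cyclic alkenylalanate 15 (not isolated)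
Conditions: NaAlH2(OCH2CH2OMe)2, THF, 0 °C to rt; EtOAc, −78 °C; I2, −78 to 0 °C
Reagents that add atoms: iodine, II
Why: Alkoxide-directed trans-hydroalumination of the propargylic alcohol places aluminium on the distal alkyne carbon (future C7) cis to the carbinol carbon, and iodinolysis with retention gives the Z-iodide, so that whatever replaces iodine will sit cis to C5.

Step 9
Reactants: 10 methyl (2S,5R)-2-methyl-5-[(2S)-2-(triethylsilyloxy)but-3-en-2-yl]oxolane-2-carboxylate; 16 rac-(4Z)-5-iodo-2,6-dimethylhepta-1,4-dien-3-ol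
Product: 18 methyl (2S,5R)-5-[(2S,5E,7RS)-7-hydroxy-8-methyl-5-(propan-2-yl)-2-(triethylsilyloxy)nona-5,8-dien-2-yl]-2-methyloxolane-2-carboxylate, via B-alkyl-9-BBN 17 (not isolated)
Conditions: 10, 9-BBN-H (1.2 equiv), THF, rt; aq Cs2CO3; then 16, PdCl2(dppf) (5 mol %), AsPh3, DMF, rt to 40 °C
Reagents that add atoms: none
Why: Anti-Markovnikov hydroboration of the vinyl group followed by B-alkyl Suzuki–Miyaura coupling with the alkenyl iodide forms C8–C7 with retention of alkene geometry, so C8 ends cis to C5 and isopropyl trans to it, while the ester and the free hydroxyl are tolerated and residual B–H is destroyed by the aqueous base before the isopropenyl group is present.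

Step 10
Reactants: 18 methyl (2S,5R)-5-[(2S,5E,7RS)-7-hydroxy-8-methyl-5-(propan-2-yl)-2-(triethylsilyloxy)nona-5,8-dien-2-yl]-2-methyloxolane-2-carboxylate
Product: 19 (2S,5R)-5-[(2S,5E,7RS)-7-hydroxy-8-methyl-5-(propan-2-yl)-2-(triethylsilyloxy)nona-5,8-dien-2-yl]-2-methyloxolane-2-carboxylic acid
Conditions: LiOH, THF–MeOH–H2O, rt to 40 °C; HCl (aq) to pH 4–5, 0 °C
Reagents that add atoms: lithium hydroxide, [Li+].[OH-]
Why: Saponification of the methyl ester (acyl–oxygen cleavage by hydroxide) is assisted by the α-alkoxy group, and the tertiary silyl ether, the diene and the carbinol are stable to aqueous base and to the brief, cold, mildly acidic work-up.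

Step 11
Reactants: 19 (2S,5R)-5-[(2S,5E,7RS)-7-hydroxy-8-methyl-5-(propan-2-yl)-2-(triethylsilyloxy)nona-5,8-dien-2-yl]-2-methyloxolane-2-carboxylic acid
Product: 21 macrolactone C1(=O)–O–C5 (ring atoms C1/O/C5–C14; 5-isopropenyl; 6E; 7-isopropyl; 10S methyl and triethylsilyloxy; 11R,14S cis-tetrahydrofuran; 14-methyl; both C5 epimers), via mixed anhydride 20 (not isolated)
Conditions: 2-methyl-6-nitrobenzoic anhydride, DMAP, CH2Cl2 (1 mM), rt, syringe-pump addition of 19
Reagents that add atoms: none
Why: Shiina macrolactonisation activates the acid as a mixed anhydride that DMAP transfers to the secondary C5 hydroxyl at room temperature and high dilution, mild enough for the doubly allylic carbinol, and the cis-tetrahydrofuran together with the cis ring bonds at C6=C7 pre-folds the chain for closure.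

Step 12
Reactants: 21 macrolactone C1(=O)–O–C5 (both C5 epimers)
Product: 22 2-methylene cyclic ether: 21 with C1=O replaced by C1=C2H2 (exocyclic enol ether; 10S,11R,14S; 6E; both C5 epimers)
Conditions: Cp2Ti(μ-Cl)(μ-CH2)AlMe2 (2 equiv), pyridine, THF–PhMe, −40 to 0 °C; aq NaOH, −20 °C; filtration through basic Al2O3
Reagents that add atoms: Tebbe reagent Cp2Ti(μ-Cl)(μ-CH2)AlMe2, C[Al-]1(C)C[Ti]([Cl+]1)(C1C=CC=C1)C1C=CC=C1
Why: Tebbe methylenation through the titanium methylidene and an oxatitanacyclobutane converts the lactone carbonyl into the exocyclic enol ether at or below 0 °C, well under the temperature of the rearrangement so that no C1 ketone is exposed to the methylidene, in a pyridine-buffered medium that ties up the aluminium Lewis acid, and because C14 bears no hydrogen the new double bond cannot migrate into the ring.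

Step 13
Reactants: 22 2-methylene cyclic ether (both C5 epimers)
Product: 23 (4E,6E,10S,11R,14S)-11,14-epoxy-4,10,14-trimethyl-7-(propan-2-yl)-10-(triethylsilyloxy)cyclotetradeca-4,6-dien-1-one
Conditions: PhMe (5 mM, degassed), Et3N (5 mol %), 80 to 110 °C
Reagents that add atoms: none
Why: A thermal Claisen rearrangement, the concerted suprafacial [3,3]-shift of the allyl vinyl ether unit C2=C1–O–C5–C4=C3, creates the C2–C3 σ-bond while the O–C5 bond is cleaved, which turns C1 into a ketone carbonyl and places the new alkene at C4=C5. The closest known reaction type is the two-carbon ring expansion of lactone-derived 2-methylene oxacycles bearing a 1-alkenyl group on the ring carbinol carbon, familiar for medium rings and applied here to a 12-membered ether. The 14-membered carbocycle is formed by ring enlargement rather than by joining two chain ends: the oxacycle gives up its ring oxygen to the carbonyl and takes up C2, C3 and C4 through a six-membered transition state. No stereocentre is created and the C5 stereocentre becomes an sp2 carbon, so both epimers of 22 should converge on 23. The 4E geometry is required and should arise from the transition state in which the ring bond C5–C6 is pseudo-equatorial and thus remote from the substituted C14 on C1, an arrangement that the long C6–C14 tether can span. Site selectivity is also required, namely bonding of C2 to the isopropenyl CH2 (C3) and not to C7 of the ring alkene, which is fully substituted and would have to become a quaternary centre, and the pericyclic path must outrun heterolysis of the doubly allylic C5–O bond, which the amine-buffered medium free of Brønsted and Lewis acids should secure.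

Step 14
Reactants: 23 (4E,6E,10S,11R,14S)-11,14-epoxy-4,10,14-trimethyl-7-(propan-2-yl)-10-(triethylsilyloxy)cyclotetradeca-4,6-dien-1-one
Product: 24 (1R,4E,6E,10S,11R,14S)-11,14-epoxy-4,10,14-trimethyl-7-(propan-2-yl)-10-(triethylsilyloxy)cyclotetradeca-4,6-dien-1-ol
Conditions: (S)-2-methyl-CBS-oxazaborolidine (0.5 equiv), catecholborane, PhMe, −78 to −30 °C
Reagents that add atoms: none
Why: Corey–Bakshi–Shibata reduction under reagent control, in which the catalyst reads the quaternary C14 as the large and C2H2 as the small ketone substituent so that the (S)-oxazaborolidine should deliver hydride to give the 1R carbinol, while catecholborane at low temperature spares the diene.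

Step 15
Reactants: 24 (1R,4E,6E,10S,11R,14S)-11,14-epoxy-4,10,14-trimethyl-7-(propan-2-yl)-10-(triethylsilyloxy)cyclotetradeca-4,6-dien-1-ol
Product: 25 (1R,4E,6E,10S,11R,14S)-11,14-epoxy-4,10,14-trimethyl-7-(propan-2-yl)-10-(triethylsilyloxy)cyclotetradeca-4,6-dien-1-yl acetate
Conditions: Ac2O, pyridine, DMAP (cat.), CH2Cl2, rt
Reagents that add atoms: acetic anhydride, CC(=O)OC(C)=O
Why: DMAP-catalysed acylation esterifies the only free hydroxyl with retention at C1, and because the tertiary C10 oxygen is still silylated no selectivity between hydroxyls is required.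

Step 16
Reactants: 25 (1R,4E,6E,10S,11R,14S)-11,14-epoxy-4,10,14-trimethyl-7-(propan-2-yl)-10-(triethylsilyloxy)cyclotetradeca-4,6-dien-1-yl acetate
Product: 26 (1R,4E,6E,10S,11R,14S)-11,14-epoxy-10-hydroxy-4,10,14-trimethyl-7-(propan-2-yl)cyclotetradeca-4,6-dien-1-yl acetate (target)
Conditions: HF·pyridine, pyridine, THF, 0 °C to rt
Reagents that add atoms: none
Why: Buffered fluoride desilylation cleaves the Si–O bond of the tertiary triethylsilyl ether without touching the acetate, the diene or any stereocentre.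

**Compound list**

1 | (S)-linalool, (3S)-3,7-dimethylocta-1,6-dien-3-ol | C=C[C@@](C)(O)CCC=C(C)C | starting material
2 | (2E,6S)-2,6-dimethylocta-2,7-diene-1,6-diol | C=C[C@@](C)(O)CC/C=C(\C)CO | intermediate
3 | (3S)-5-[(2S,3S)-3-(hydroxymethyl)-3-methyloxiran-2-yl]-3-methylpent-1-en-3-ol | C=C[C@@](C)(O)CC[C@@H]1O[C@@]1(C)CO | intermediate
4 | (2S)-2-[(2R,5S)-5-ethenyl-5-methyloxolan-2-yl]propane-1,2-diol | OC[C@](C)(O)[C@H]2CC[C@](C=C)(C)O2 | intermediate
5 | (2R,5S)-2-[(2S)-1,2-bis(triethylsilyloxy)propan-2-yl]-5-ethenyl-5-methyloxolane | CC[Si](CC)(CC)OC[C@](C)(O[Si](CC)(CC)CC)[C@H]2CC[C@](C=C)(C)O2 | intermediate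
6 | (2S,5R)-5-[(2S)-1,2-bis(triethylsilyloxy)propan-2-yl]-2-methyloxolane-2-carbaldehyde | CC[Si](CC)(CC)OC[C@](C)(O[Si](CC)(CC)CC)[C@H]2CC[C@](C=O)(C)O2 | intermediate
7 | methyl (2S,5R)-5-[(2S)-1,2-bis(triethylsilyloxy)propan-2-yl]-2-methyloxolane-2-carboxylate | CC[Si](CC)(CC)OC[C@](C)(O[Si](CC)(CC)CC)[C@H]2CC[C@](C(=O)OC)(C)O2 | intermediate
8 | {(2S)-2-[(2R,5S)-5-(methoxycarbonyl)-5-methyloxolan-2-yl]-2-(triethylsilyloxy)propoxy}dimethylsulfonium chloride | C[S+](C)OC[C@](C)(O[Si](CC)(CC)CC)[C@H]2CC[C@](C(=O)OC)(C)O2.[Cl-] | intermediate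
9 | methyl (2S,5R)-2-methyl-5-[(2R)-1-oxo-2-(triethylsilyloxy)propan-2-yl]oxolane-2-carboxylate | O=C[C@](C)(O[Si](CC)(CC)CC)[C@H]2CC[C@](C(=O)OC)(C)O2 | intermediate
10 | methyl (2S,5R)-2-methyl-5-[(2S)-2-(triethylsilyloxy)but-3-en-2-yl]oxolane-2-carboxylate | C=C[C@](C)(O[Si](CC)(CC)CC)[C@H]2CC[C@](C(=O)OC)(C)O2 | intermediate
11 | 3-methylbut-1-yne | CC(C)C#C | starting material
12 | methacrolein, 2-methylprop-2-enal | C=C(C)C=O | starting material
13 | lithium 3-methylbut-1-yn-1-ide | [Li]C#CC(C)C | intermediate
14 | rac-2,6-dimethylhept-1-en-4-yn-3-ol | C=C(C)C(O)C#CC(C)C | intermediate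
15 | sodium cyclic alkenylalanate (five-membered ring O–Al–C7=C6–C5, two 2-methoxyethoxy groups on aluminium), racemic | [Na+].CC(C)C1=CC(C(C)=C)O[Al-]1(OCCOC)OCCOC | intermediate
16 | rac-(4Z)-5-iodo-2,6-dimethylhepta-1,4-dien-3-ol | C=C(C)C(O)/C=C(\I)C(C)C | intermediate
17 | methyl (2S,5R)-5-[(2S)-4-(9-borabicyclo[3.3.1]nonan-9-yl)-2-(triethylsilyloxy)butan-2-yl]-2-methyloxolane-2-carboxylate | C1CC2CCCC(C1)B2CC[C@](C)(O[Si](CC)(CC)CC)[C@H]3CC[C@](C(=O)OC)(C)O3 | intermediate
18 | methyl (2S,5R)-5-[(2S,5E,7RS)-7-hydroxy-8-methyl-5-(propan-2-yl)-2-(triethylsilyloxy)nona-5,8-dien-2-yl]-2-methyloxolane-2-carboxylate | C=C(C)C(O)/C=C(/C(C)C)CC[C@](C)(O[Si](CC)(CC)CC)[C@H]2CC[C@](C(=O)OC)(C)O2 | intermediate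
19 | (2S,5R)-5-[(2S,5E,7RS)-7-hydroxy-8-methyl-5-(propan-2-yl)-2-(triethylsilyloxy)nona-5,8-dien-2-yl]-2-methyloxolane-2-carboxylic acid | C=C(C)C(O)/C=C(/C(C)C)CC[C@](C)(O[Si](CC)(CC)CC)[C@H]2CC[C@](C(=O)O)(C)O2 | intermediate
20 | mixed anhydride of acid 19 with 2-methyl-6-nitrobenzoic acid | C=C(C)C(O)/C=C(/C(C)C)CC[C@](C)(O[Si](CC)(CC)CC)[C@H]2CC[C@](C(=O)OC(=O)c3c(C)cccc3[N+](=O)[O-])(C)O2 | intermediate
21 | macrolactone C1(=O)–O–C5 (ring atoms C1, O, C5–C14; 5-isopropenyl; 6E; 7-isopropyl; 10S methyl and triethylsilyloxy; 11R,14S cis-tetrahydrofuran; 14-methyl; both C5 epimers) | O=C1OC(C(C)=C)/C=C(/C(C)C)CC[C@](C)(O[Si](CC)(CC)CC)[C@H]2CC[C@]1(C)O2 | intermediate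
22 | 2-methylene cyclic ether, the C1=CH2 analogue of 21 (10S,11R,14S; 6E; both C5 epimers) | C=C1OC(C(C)=C)/C=C(/C(C)C)CC[C@](C)(O[Si](CC)(CC)CC)[C@H]2CC[C@]1(C)O2 | intermediate
23 | (4E,6E,10S,11R,14S)-11,14-epoxy-4,10,14-trimethyl-7-(propan-2-yl)-10-(triethylsilyloxy)cyclotetradeca-4,6-dien-1-one | O=C1CC/C(C)=C/C=C(/C(C)C)CC[C@](C)(O[Si](CC)(CC)CC)[C@H]2CC[C@]1(C)O2 | intermediate
24 | (1R,4E,6E,10S,11R,14S)-11,14-epoxy-4,10,14-trimethyl-7-(propan-2-yl)-10-(triethylsilyloxy)cyclotetradeca-4,6-dien-1-ol | O[C@@H]1CC/C(C)=C/C=C(/C(C)C)CC[C@](C)(O[Si](CC)(CC)CC)[C@H]2CC[C@]1(C)O2 | intermediate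
25 | (1R,4E,6E,10S,11R,14S)-11,14-epoxy-4,10,14-trimethyl-7-(propan-2-yl)-10-(triethylsilyloxy)cyclotetradeca-4,6-dien-1-yl acetate | CC(=O)O[C@@H]1CC/C(C)=C/C=C(/C(C)C)CC[C@](C)(O[Si](CC)(CC)CC)[C@H]2CC[C@]1(C)O2 | intermediate
26 | (1R,4E,6E,10S,11R,14S)-11,14-epoxy-10-hydroxy-4,10,14-trimethyl-7-(propan-2-yl)cyclotetradeca-4,6-dien-1-yl acetate | CC(=O)O[C@@H]1CC/C(C)=C/C=C(/C(C)C)CC[C@](C)(O)[C@H]2CC[C@]1(C)O2 | target

**Step count and risks**

Total step count: 16. Longest linear sequence: 14 steps (steps 1–6 and 9–16); the alkenyl iodide branch is steps 7–8.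

Steps most likely to fail:

Step 13. The rearrangement may pass through a transition state with C6 pseudo-axial and deliver the Z alkene, may engage the ring alkene, or may be overtaken by heterolysis of the doubly allylic C5–O bond. The two C5 epimers may also react at very different rates. The fallback sets out from hydroxy ester 18 and returns at ketone 23, making the same C2–C3 bond in an acyclic chair. Johnson–Claisen rearrangement of 18 with trimethyl orthoacetate and catalytic propionic acid (PhMe, 110 °C) should attack the unhindered isopropenyl terminus and give the E alkene through the usual 1,3-diaxial control, affording the dimethyl diester F1. Dieckmann cyclisation (KN(SiMe3)2, THF, high dilution), in which only the C2 ester can form an enolate and the non-enolisable C14 ester is the acceptor, should give the macrocyclic β-keto ester F2. Krapcho demethoxycarbonylation (LiCl, wet DMSO, 130 °C) then leads to 23.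

Step 11. Intermolecular acylation (dimers, oligomers) may outrun closure of the strained lactone ring, and the activated doubly allylic ester may ionise. The fallback sets out from seco acid 19 and returns at ketone 23, closing the ring by a C–C bond instead. Excess MeLi (THF, 0 °C, quench into Me3SiCl and aq NH4Cl) should convert the carboxylic acid into the methyl ketone, giving the hydroxy methyl ketone F3. MsCl, Et3N and LiCl (DMF, 0 °C) should convert the doubly allylic alcohol with allylic transposition into the conjugated primary E-allylic chloride F4 (chlorine on C3). KN(SiMe3)2 at high dilution (THF, −78 to 0 °C) then generates the only possible enolate (at C2), whose intramolecular C-alkylation forms C2–C3 and gives 23.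

Step 9. Oxidative addition and transmetalation at the hindered α-isopropyl alkenyl iodide may be slow, so that protodeboronation or β-hydride elimination of the alkyl group takes over. The fallback sets out from vinyl ester 10 and returns at 18, replacing the borane by an organozinc. Hydroboration and oxidation (9-BBN-H, THF; NaBO3, H2O) should give the primary alcohol F5, and I2, PPh3 and imidazole (CH2Cl2, 0 °C) the primary iodide F6. Zinc insertion (Zn dust, LiCl, THF, 40 °C), which tolerates the ester, gives the alkylzinc iodide F7. Negishi coupling with 16 under hydroxyl-tolerant conditions (Pd(OAc)2, SPhos, THF, slow addition of the zinc reagent) then forms C8–C7 with retention and gives 18.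

Further compounds
F1 | step 13 | methyl (2S,5R)-5-[(2S,5E,7E)-11-methoxy-8-methyl-11-oxo-5-(propan-2-yl)-2-(triethylsilyloxy)undeca-5,7-dien-2-yl]-2-methyloxolane-2-carboxylate | COC(=O)CC/C(C)=C/C=C(/C(C)C)CC[C@](C)(O[Si](CC)(CC)CC)[C@H]2CC[C@](C(=O)OC)(C)O2
F2 | step 13 | methyl (4E,6E,10S,11R,14S)-11,14-epoxy-4,10,14-trimethyl-1-oxo-7-(propan-2-yl)-10-(triethylsilyloxy)cyclotetradeca-4,6-diene-2-carboxylate (C2 epimers) | COC(=O)C1C/C(C)=C/C=C(/C(C)C)CC[C@](C)(O[Si](CC)(CC)CC)[C@H]2CC[C@](C1=O)(C)O2
F3 | step 11 | 1-{(2S,5R)-5-[(2S,5E,7RS)-7-hydroxy-8-methyl-5-(propan-2-yl)-2-(triethylsilyloxy)nona-5,8-dien-2-yl]-2-methyloxolan-2-yl}ethan-1-one | C=C(C)C(O)/C=C(/C(C)C)CC[C@](C)(O[Si](CC)(CC)CC)[C@H]2CC[C@](C(C)=O)(C)O2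
F4 | step 11 | 1-{(2S,5R)-5-[(2S,5E,7E)-9-chloro-8-methyl-5-(propan-2-yl)-2-(triethylsilyloxy)nona-5,7-dien-2-yl]-2-methyloxolan-2-yl}ethan-1-one | ClC/C(C)=C/C=C(/C(C)C)CC[C@](C)(O[Si](CC)(CC)CC)[C@H]2CC[C@](C(C)=O)(C)O2
F5 | step 9 | methyl (2S,5R)-5-[(2S)-4-hydroxy-2-(triethylsilyloxy)butan-2-yl]-2-methyloxolane-2-carboxylate | OCC[C@](C)(O[Si](CC)(CC)CC)[C@H]2CC[C@](C(=O)OC)(C)O2
F6 | step 9 | methyl (2S,5R)-5-[(2S)-4-iodo-2-(triethylsilyloxy)butan-2-yl]-2-methyloxolane-2-carboxylate | ICC[C@](C)(O[Si](CC)(CC)CC)[C@H]2CC[C@](C(=O)OC)(C)O2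
F7 | step 9 | {(3S)-3-[(2R,5S)-5-(methoxycarbonyl)-5-methyloxolan-2-yl]-3-(triethylsilyloxy)butyl}zinc iodide | I[Zn]CC[C@](C)(O[Si](CC)(CC)CC)[C@H]2CC[C@](C(=O)OC)(C)O2
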